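Numbering: oxolane ring O1, C2 (ring A = 3-hydroxy-4,5-dimethoxyphenyl), C3 (CH3), C4 (CH3), C5 (ring B = 3,4,5-trimethoxyphenyl). The target is 2R,3S,4S,5S, which means 2,3-cis, 3,4-trans, 4,5-trans, with rings A and B cis.
Cuts: first C5–C(ipso) of ring B together with C5–H, leading back to γ-lactone 11 (C5 as C=O) and aryl bromide 12. Then C4–CH3 (enolate methylation), O1–C5 (oxidative lactonisation) and C2–C3 (crotylboration of the ring A aldehyde).
Enabling feature: C5 lies between O1 and ring B, so it can be carried at the carboxyl level, take up ring B as a carbanion, and then ionise to a cation shared by O1 and ring B. Ring A on C2 and CH3 on C3 fill the face on which ring B must end, so ring B comes first and the small hydride comes last, from the open face.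
Forward order: the chain C2–C5 is grown on ring A, the oxolane is closed as a lactone, C4 is methylated, and ring B is joined last. The helper oxygen on C5 leaves in that same flask and the phenol TIPS group leaves in the final step.
Stereochemistry: C2 and C3 come from a catalyst-controlled (Z)-crotylboration. C4 and C5 come from the substrate, by attack anti to ring A and C3–CH3 in both cases.

Key step: step 6

Remark: 1, 3, 12 and the catalyst of step 2 are taken as commercial, and the sense of induction in step 2 is taken from the re-face attack known for benzaldehyde under the (R) catalyst.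

Step 1
Reactants: 1 3-hydroxy-4,5-dimethoxybenzaldehyde
Product: 2 3,4-dimethoxy-5-(triisopropylsilyloxy)benzaldehyde
Conditions: TIPSCl, imidazole, DMF, rt
Reagents that add atoms: chlorotriisopropylsilane (TIPSCl) CC(C)[Si](Cl)(C(C)C)C(C)C
Why: Imidazole-promoted silyl ether formation masks the ring A phenol against the oxidant of step 4, the base and MeI of step 5 and the aryllithium of step 6, and the bulky TIPS group should outlast all of them.

Step 2
Reactants: 2 3,4-dimethoxy-5-(triisopropylsilyloxy)benzaldehyde; 3 (Z)-crotylboronic acid pinacol ester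
Product: 5 (1R,2S)-1-[3,4-dimethoxy-5-(triisopropylsilyloxy)phenyl]-2-methylbut-3-en-1-ol, via pinacol borate ester 4 (not isolated)
Conditions: (R)-TRIP [(R)-3,3'-bis(2,4,6-triisopropylphenyl)-1,1'-binaphthyl-2,2'-diyl hydrogen phosphate, 5 mol %], toluene, -30 °C; aqueous work-up
Reagents that add atoms: none
Why: In this chiral phosphoric acid catalysed crotylboration the closed chair (Zimmerman–Traxler) transition state turns the Z geometry of 3 into the syn (later 2,3-cis) relationship, and the (R) catalyst should direct attack to the re face of the aldehyde, setting C2 as R and C3 as S.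

Step 3
Reactants: 5 (1R,2S)-1-[3,4-dimethoxy-5-(triisopropylsilyloxy)phenyl]-2-methylbut-3-en-1-ol
Product: 7 (1R,2S)-1-[3,4-dimethoxy-5-(triisopropylsilyloxy)phenyl]-2-methylbutane-1,4-diol, via B-alkyl-9-BBN adduct 6 (not isolated)
Conditions: 9-BBN, THF, 0 °C to rt; then 30% H2O2, aq NaOAc, 0 °C to rt
Reagents that add atoms: hydrogen peroxide OO
Why: In this hydroboration and oxidation the bulky 9-BBN places boron on the terminal carbon only (anti-Markovnikov), no stereocenter is touched, and the acetate-buffered peroxide should spare the aryl silyl ether.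

Step 4
Reactants: 7 (1R,2S)-1-[3,4-dimethoxy-5-(triisopropylsilyloxy)phenyl]-2-methylbutane-1,4-diol
Product: 9 (4S,5R)-5-[3,4-dimethoxy-5-(triisopropylsilyloxy)phenyl]-4-methyldihydrofuran-2(3H)-one, via lactol 8 (not isolated)
Conditions: TEMPO (cat.), PhI(OAc)2, CH2Cl2, rt
Reagents that add atoms: none
Why: In this oxoammonium (TEMPO) oxidative lactonisation the unhindered primary alcohol reacts first, the aldehyde is caught by the C2 hydroxyl as lactol 8 (5-exo-trig), and 8 is oxidised on to the lactone, so O1–C5 closes with C2 and C3 untouched.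

Step 5
Reactants: 9 (4S,5R)-5-[3,4-dimethoxy-5-(triisopropylsilyloxy)phenyl]-4-methyldihydrofuran-2(3H)-one
Product: 11 (3S,4S,5R)-5-[3,4-dimethoxy-5-(triisopropylsilyloxy)phenyl]-3,4-dimethyldihydrofuran-2(3H)-one, via lithium enolate 10 (not isolated)
Conditions: LiN(SiMe3)2, THF, -78 °C; then MeI, -78 to -40 °C
Reagents that add atoms: iodomethane (MeI) CI
Why: In this lactone enolate alkylation ring A and the neighbouring methyl group both shield the top face of the planar enolate 10, so MeI should enter from the bottom face and set the new center (C4 of the target) as S, trans to the C3 methyl group.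

Step 6
Reactants: 11 (3S,4S,5R)-5-[3,4-dimethoxy-5-(triisopropylsilyloxy)phenyl]-3,4-dimethyldihydrofuran-2(3H)-one; 12 5-bromo-1,2,3-trimethoxybenzene
Product: 16 (2R,3S,4S,5S)-2-[3,4-dimethoxy-5-(triisopropylsilyloxy)phenyl]-3,4-dimethyl-5-(3,4,5-trimethoxyphenyl)tetrahydrofuran, via aryllithium 13 (not isolated), via hemiketal 14 (not isolated), via oxocarbenium ion 15 (not isolated)
Conditions: 12, n-BuLi, Et2O, -78 to 0 °C; then 11 in toluene, -78 °C; AcOH (1 equiv), -78 °C; then CH2Cl2, Et3SiH, BF3·OEt2, -78 °C; aq NaHCO3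
Reagents that add atoms: none
Why: Br/Li exchange turns 12 into aryllithium 13, which adds once to the lactone carbonyl C5 of 11 and so forms the bond between C5 and ring B, a second addition being held back because the lithium alkoxide of the tetrahedral adduct persists at -78 °C and C4 is branched. After protonation the adduct rests as hemiketal 14, whose O1–C5 bond is kept or re-formed by 5-exo-trig attack of the C2 oxygen on the aryl ketone tautomer, and BF3 then removes the C5 hydroxyl to give oxocarbenium ion 15, stabilised by O1 and ring B. Et3SiH transfers hydride to C5 of 15, so the helper oxygen leaves and the last stereocenter is set in the same flask. The closest known reaction type is the preparation of C-aryl glycosides and of 2,5-diaryltetrahydrofuran lignans by aryllithium addition to a lactone followed by Lewis acid and hydride reduction of the lactol. C5 is controlled by the substrate: in the envelope of 15 that keeps both methyl groups pseudo-equatorial, ring A stands pseudo-axial on the top face beside the C3 methyl group, so hydride should enter from inside the envelope on the open bottom face and push ring B to the top face, trans to the C4 methyl group and cis to ring A (5S). The step also needs retention at the acid-labile benzylic C2, which should be secured by the low temperature and by ring A itself, whose para methoxy group is twisted out of conjugation by its two ortho oxygen substituents and so supports opening of O1–C2 poorly.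

Step 7
Reactants: 16 (2R,3S,4S,5S)-2-[3,4-dimethoxy-5-(triisopropylsilyloxy)phenyl]-3,4-dimethyl-5-(3,4,5-trimethoxyphenyl)tetrahydrofuran
Product: 17 5-[(2R,3S,4S,5S)-3,4-dimethyl-5-(3,4,5-trimethoxyphenyl)tetrahydrofuran-2-yl]-2,3-dimethoxyphenol
Conditions: Bu4NF, AcOH, THF, 0 °C
Reagents that add atoms: none
Why: Fluoride desilylation, driven by the strong Si–F bond, cleaves only the aryl silyl ether, acetic acid buffers the phenoxide, and neither reagent should touch the two benzylic ether bonds or any stereocenter.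

Compound list
1 | 3-hydroxy-4,5-dimethoxybenzaldehyde | COc1cc(C=O)cc(O)c1OC | starting material
2 | 3,4-dimethoxy-5-(triisopropylsilyloxy)benzaldehyde | COc1cc(C=O)cc(O[Si](C(C)C)(C(C)C)C(C)C)c1OC | intermediate
3 | (Z)-crotylboronic acid pinacol ester | C/C=C\CB1OC(C)(C)C(C)(C)O1 | starting material
4 | pinacol borate ester of 5 | COc1cc([C@H](OB2OC(C)(C)C(C)(C)O2)[C@@H](C)C=C)cc(O[Si](C(C)C)(C(C)C)C(C)C)c1OC | intermediate
5 | (1R,2S)-1-[3,4-dimethoxy-5-(triisopropylsilyloxy)phenyl]-2-methylbut-3-en-1-ol | COc1cc([C@H](O)[C@@H](C)C=C)cc(O[Si](C(C)C)(C(C)C)C(C)C)c1OC | intermediate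
6 | B-alkyl-9-BBN adduct of 5 | COc1cc([C@H](O)[C@@H](C)CCB2C3CCCC2CCC3)cc(O[Si](C(C)C)(C(C)C)C(C)C)c1OC | intermediate
7 | (1R,2S)-1-[3,4-dimethoxy-5-(triisopropylsilyloxy)phenyl]-2-methylbutane-1,4-diol | COc1cc([C@H](O)[C@@H](C)CCO)cc(O[Si](C(C)C)(C(C)C)C(C)C)c1OC | intermediate
8 | lactol, (4S,5R)-5-aryl-4-methyltetrahydrofuran-2-ol, both anomers | COc1cc([C@@H]2OC(O)C[C@@H]2C)cc(O[Si](C(C)C)(C(C)C)C(C)C)c1OC | intermediate
9 | (4S,5R)-5-[3,4-dimethoxy-5-(triisopropylsilyloxy)phenyl]-4-methyldihydrofuran-2(3H)-one | COc1cc([C@@H]2OC(=O)C[C@@H]2C)cc(O[Si](C(C)C)(C(C)C)C(C)C)c1OC | intermediate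
10 | lithium enolate of 9 | COc1cc([C@@H]2OC(O[Li])=C[C@@H]2C)cc(O[Si](C(C)C)(C(C)C)C(C)C)c1OC | intermediate
11 | (3S,4S,5R)-5-[3,4-dimethoxy-5-(triisopropylsilyloxy)phenyl]-3,4-dimethyldihydrofuran-2(3H)-one | COc1cc([C@@H]2OC(=O)[C@@H](C)[C@@H]2C)cc(O[Si](C(C)C)(C(C)C)C(C)C)c1OC | intermediate
12 | 5-bromo-1,2,3-trimethoxybenzene | COc1cc(Br)cc(OC)c1OC | starting material
13 | 3,4,5-trimethoxyphenyllithium | COc1cc([Li])cc(OC)c1OC | intermediate
14 | hemiketal, (3S,4S,5R)-5-aryl-3,4-dimethyl-2-(3,4,5-trimethoxyphenyl)tetrahydrofuran-2-ol, both anomers | COc1cc([C@@H]2OC(O)(c3cc(OC)c(OC)c(OC)c3)[C@@H](C)[C@@H]2C)cc(O[Si](C(C)C)(C(C)C)C(C)C)c1OC | intermediate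
15 | oxocarbenium ion (O1=C5 cation bearing ring B) | COc1cc([C@@H]2[O+]=C(c3cc(OC)c(OC)c(OC)c3)[C@@H](C)[C@@H]2C)cc(O[Si](C(C)C)(C(C)C)C(C)C)c1OC | intermediate
16 | (2R,3S,4S,5S)-2-[3,4-dimethoxy-5-(triisopropylsilyloxy)phenyl]-3,4-dimethyl-5-(3,4,5-trimethoxyphenyl)tetrahydrofuran | COc1cc([C@@H]2O[C@H](c3cc(OC)c(OC)c(OC)c3)[C@@H](C)[C@@H]2C)cc(O[Si](C(C)C)(C(C)C)C(C)C)c1OC | intermediate
17 | 5-[(2R,3S,4S,5S)-3,4-dimethyl-5-(3,4,5-trimethoxyphenyl)tetrahydrofuran-2-yl]-2,3-dimethoxyphenol | COc1cc([C@@H]2O[C@H](c3cc(OC)c(OC)c(OC)c3)[C@@H](C)[C@@H]2C)cc(O)c1OC | target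

Total step count: 7. Longest linear sequence: 7 steps (1, 2, 5, 7, 9, 11, 16, 17).

Steps most likely to fail

Step 6. Four processes could defeat it:
- enolisation of 11 in place of addition;
- a second addition of 13 after ring opening;
- Lewis acid opening of the O1–C2 bond with loss of configuration at C2;
- insufficient facial selectivity in the hydride transfer.

The fallback sets out from 11 and comes back at 16. It replaces the ionic reduction by a radical one under neutral conditions. Lawesson's reagent in hot toluene would convert 11 into the thionolactone F1. Aryllithium 13 would add to the C=S carbon at -78 °C, and MeI would trap the thiolate to give the mixed S-methyl thioketal F2. Ph3SnH and AIBN in hot toluene would then cleave the C5–S bond. The tertiary, benzylic, O1-stabilised C5 radical should take hydrogen from the stannane on the open bottom face, giving 16. No Lewis acid is present, so O1–C2 cannot ionise.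

Step 2. Enantiofacial or syn/anti control may be insufficient in the catalysed crotylboration of this hindered, electron-rich aldehyde. The fallback sets out from 2 and comes back at 5. It moves the source of asymmetry to a covalently bound auxiliary.
- An Evans syn-aldol reaction of 2 with the dibutylboron enolate of commercial (R)-4-benzyl-3-propionyl-1,3-oxazolidin-2-one (Bu2BOTf, Et3N, CH2Cl2, -78 to 0 °C) would give the syn-aldol imide F3.
- LiBH4 in wet Et2O would remove the auxiliary reductively and give the 1,3-diol F4.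
- TEMPO and PhI(OAc)2 would oxidise its primary alcohol to the β-hydroxy aldehyde F5.
- Wittig methylenation with Ph3P=CH2 (from Ph3PCH3Br and KN(SiMe3)2, THF, -78 °C) would give 5.

Step 4. The electron-rich benzylic C2 carbinol may be oxidised before the lactol has formed, which would erase C2. The fallback sets out from 5 and comes back at 9. It masks C2–OH and closes the ring by lactonisation of an acid instead of by lactol oxidation.
- TESCl and imidazole would give the triethylsilyl ether F6.
- 9-BBN followed by buffered H2O2 would give the primary alcohol F7.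
- TEMPO and PhI(OAc)2 in aqueous MeCN would give the carboxylic acid F8.
- AcOH in THF and water would remove only the alkyl TES group, whereupon the γ-hydroxy acid should close to 9.

Further compounds
F1 | step 6 | (3S,4S,5R)-5-[3,4-dimethoxy-5-(triisopropylsilyloxy)phenyl]-3,4-dimethyldihydrofuran-2(3H)-thione | COc1cc([C@@H]2OC(=S)[C@@H](C)[C@@H]2C)cc(O[Si](C(C)C)(C(C)C)C(C)C)c1OC
F2 | step 6 | (3S,4S,5R)-5-[3,4-dimethoxy-5-(triisopropylsilyloxy)phenyl]-3,4-dimethyl-2-(methylsulfanyl)-2-(3,4,5-trimethoxyphenyl)tetrahydrofuran, both epimers at the thioketal carbon | COc1cc([C@@H]2OC(SC)(c3cc(OC)c(OC)c(OC)c3)[C@@H](C)[C@@H]2C)cc(O[Si](C(C)C)(C(C)C)C(C)C)c1OC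
F3 | step 2 | (4R)-4-benzyl-3-[(2R,3R)-3-[3,4-dimethoxy-5-(triisopropylsilyloxy)phenyl]-3-hydroxy-2-methylpropanoyl]-1,3-oxazolidin-2-one | COc1cc([C@H](O)[C@@H](C)C(=O)N2C(=O)OC[C@H]2Cc2ccccc2)cc(O[Si](C(C)C)(C(C)C)C(C)C)c1OC
F4 | step 2 | (1R,2S)-1-[3,4-dimethoxy-5-(triisopropylsilyloxy)phenyl]-2-methylpropane-1,3-diol | COc1cc([C@H](O)[C@@H](C)CO)cc(O[Si](C(C)C)(C(C)C)C(C)C)c1OC
F5 | step 2 | (2R,3R)-3-[3,4-dimethoxy-5-(triisopropylsilyloxy)phenyl]-3-hydroxy-2-methylpropanal | COc1cc([C@H](O)[C@@H](C)C=O)cc(O[Si](C(C)C)(C(C)C)C(C)C)c1OC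
F6 | step 4 | triethylsilyl ether of 5 | COc1cc([C@H](O[Si](CC)(CC)CC)[C@@H](C)C=C)cc(O[Si](C(C)C)(C(C)C)C(C)C)c1OC
F7 | step 4 | (3S,4R)-4-[3,4-dimethoxy-5-(triisopropylsilyloxy)phenyl]-3-methyl-4-(triethylsilyloxy)butan-1-ol | COc1cc([C@H](O[Si](CC)(CC)CC)[C@@H](C)CCO)cc(O[Si](C(C)C)(C(C)C)C(C)C)c1OC
F8 | step 4 | (3S,4R)-4-[3,4-dimethoxy-5-(triisopropylsilyloxy)phenyl]-3-methyl-4-(triethylsilyloxy)butanoic acid | COc1cc([C@H](O[Si](CC)(CC)CC)[C@@H](C)CC(=O)O)cc(O[Si](C(C)C)(C(C)C)C(C)C)c1OC
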